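Everything rests on breaking C6–C7 and C1–C10 of the hydroazulene (C1 ring-fusion CH, C2 acyloxy carbon, C4 exocyclic-methylene carbon, C5/C6 diol carbons, C7 quaternary fusion carbon, C10 tertiary carbinol). The feature used is that C1–C15, all carbons except the isovalerate, make up one continuous head-to-tail triisoprenoid chain, so the seven-membered ring (C1–C7) and the five-membered ring (C1, C7–C10) can arise in one cyclisation cascade. In the key step a class one sesquiterpene cyclase converts acyclic (2E,6E)-farnesyl diphosphate into the trans-fused C10 alcohol with a C4=C5 alkene: two rings and the C1, C7 and C10 centres in one operation. The precursor is farnesol activated as its diphosphate. The alkene then carries the C2, C5 and C6 oxidations.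

Key step: step 3

Remark 1 (numbering and faces): the same locants are used for the acyclic compounds: C6 is the oxygen-bearing chain end, and the three alkenes are C5=C4 (C15 on C4), C1=C7 (C14 on C7) and C10=C11 (C12, C13 on C11); in the bicycle β is the face of the C14 methyl and α the other face.

Remark 2 (assumption): a daucane-type cyclase that stops at the C10 cation and adds water there is assumed to be obtainable by screening and mutagenesis; the diphosphate is kept as the unmodified natural substrate so that its acceptance by the enzyme is not put at risk.

Remark 3: C2 is not approached by C–H functionalisation directed from the C10 hydroxyl, because a tether there reaches the isopropyl methyl groups first and would deliver to the β-hydrogen of C2; C2 is oxygenated through the 2,4-dien-6-one instead.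

Step 1
Reactants: 1 (2E,6E)-farnesol
Product: 2 (2E,6E)-farnesyl chloride
Conditions: NCS, Me2S, CH2Cl2, −40 to 0 °C
Reagents that add atoms: N-chlorosuccinimide, O=C1CCC(=O)N1Cl
Why: Corey–Kim chlorination, in which the alcohol is activated as an alkoxysulfonium salt and displaced by chloride at the primary carbon without allylic transposition or loss of the alkene geometry.

Step 2
Reactants: 2 (2E,6E)-farnesyl chloride; 3 tris(tetrabutylammonium) hydrogen diphosphate
Product: 4 (2E,6E)-farnesyl diphosphate (isolated as its ammonium salt)
Conditions: MeCN, rt; cation-exchange resin (NH4+ form), aq. NH4HCO3/i-PrOH; cellulose chromatography, lyophilisation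
Reagents that add atoms: tris(tetrabutylammonium) hydrogen diphosphate (3), CCCC[N+](CCCC)(CCCC)CCCC.CCCC[N+](CCCC)(CCCC)CCCC.CCCC[N+](CCCC)(CCCC)CCCC.OP(=O)([O-])OP(=O)([O-])[O-]
Why: SN2 displacement of the primary allylic chloride by the diphosphate anion in acetonitrile, the standard diphosphorylation of prenyl halides, followed by cation exchange to the water-soluble salt.

Step 3
Reactants: 4 (2E,6E)-farnesyl diphosphate
Product: 5 dauc-4-en-10β-ol (route numbering; dauc-8-en-4β-ol in the usual daucane numbering)
Conditions: recombinant daucane-type class one sesquiterpene cyclase (purified, from E. coli), MgCl2 (10 mM), HEPES buffer pH 7.5, DTT, pentane overlay, 30 °C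
Reagents that add atoms: water, O
Why: Proposed new method: Mg2+-assisted ionisation of 4 and return of the diphosphate to C4 (nerolidyl diphosphate) let the C4=C5 bond become cis; re-ionisation gives an allyl cation whose C6 terminus is attacked by C7 of the central alkene while C1 of that alkene is attacked by C10 of the distal alkene, the resulting C11 cation takes a hydride from C10, and the C10 cation is quenched by active-site water. The closest known reaction type is the one-step cyclisation of farnesyl diphosphate to daucane alcohols such as carotol by class one sesquiterpene cyclases; an enzyme releasing exactly this C10 alcohol has not been described. The seven-membered ring closes in a 7-endo mode (both carbons of the C1=C7 alkene end up in the ring) and the five-membered ring in a 5-exo mode (C11 stays outside), the second closure running together with the first because a free secondary C1 cation would be too poor. C7 and C1 are set relative to each other by antiperiplanar addition across the E-configured central alkene, which gives the trans fusion (C14 anti to H1), the absolute sense coming from the chiral fold of the chain in the active site; C10 is set by the face on which the bound water sits, syn to C14. The step needs C6–C7 bonding in place of the Markovnikov C6–C1 (bisabolyl) closure and water capture at C10 before a second hydride shift or proton loss; the substrate supplies only the E geometry of its alkenes, everything else must come from the active-site contour and is to be secured by screening daucane-type cyclases and mutating the residues around the water site.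

Step 4
Reactants: 5 dauc-4-en-10β-ol
Product: 6 10β-hydroxydauc-4-en-6-one
Conditions: Rh2(cap)4 (1 mol %), t-BuOOH (70% in water), CH2Cl2, rt
Reagents that add atoms: tert-butyl hydroperoxide, CC(C)(C)OO
Why: Dirhodium-catalysed radical allylic oxidation (Kharasch type), in which the tert-butylperoxyl radical removes hydrogen from C6, the CH2 next to the CH end of the trisubstituted alkene, and oxygen is taken up at that secondary terminus of the allyl radical, as in the 5-ene to 7-ketone oxidation of steroids; no stereocentre is formed and the tertiary alcohol is inert.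

Step 5
Reactants: 6 10β-hydroxydauc-4-en-6-one
Product: 7 10β-hydroxydauca-2,4-dien-6-one
Conditions: chloranil, t-BuOH, reflux
Reagents that add atoms: none
Why: Quinone dehydrogenation of an enone through its through-conjugated dienol (hydride abstraction from C2), the reaction that turns steroidal 4-en-3-ones into 4,6-dien-3-ones; C7 is quaternary, so no cross-conjugated isomer can form, and H1 is not touched.

Step 6
Reactants: 7 10β-hydroxydauca-2,4-dien-6-one
Product: 10 2α,10β-dihydroxydauc-4-en-6-one, via allylboronate 8 (not isolated), via deconjugated ketol 9 (not isolated)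
Conditions: CuCl (5 mol %), Xantphos, NaOtBu (10 mol %), bis(pinacolato)diboron, MeOH, THF, rt; then NaBO3·4H2O, THF/H2O, rt; then DBU (cat.), CH2Cl2, 0 °C
Reagents that add atoms: sodium perborate, [Na+].[O-]OB=O
Why: Copper-catalysed 1,6-conjugate borylation of a linear dienone whose β-carbon C4 is fully substituted, then oxidation of the C–B bond with retention and base-mediated return of the alkene into conjugation; the monovalent copper boryl should add to C2 from the α-face because the C14 methyl and the C10 oxygen both lie syn-clinal to C2 on the β-face, which sets the 2α-oxygen.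

Step 7
Reactants: 10 2α,10β-dihydroxydauc-4-en-6-one; 11 isovaleric anhydride
Product: 12 2α-isovaleroyloxy-10β-hydroxydauc-4-en-6-one
Conditions: DMAP (cat.), pyridine, CH2Cl2, 0 °C
Reagents that add atoms: isovaleric anhydride (11), CC(C)CC(=O)OC(=O)CC(C)C
Why: DMAP-catalysed acylation (nucleophilic catalysis) of the only secondary alcohol; the tertiary C10 alcohol does not react at 0 °C and the weak base keeps the δ-acyloxy enone from eliminating.

Step 8
Reactants: 12 2α-isovaleroyloxy-10β-hydroxydauc-4-en-6-one
Product: 13 2α-isovaleroyloxydauc-4-ene-6β,10β-diol
Conditions: NaBH4, CeCl3·7H2O, MeOH, −78 °C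
Reagents that add atoms: none
Why: Luche 1,2-reduction, in which hydride should enter C6 anti to the pseudo-axial C14 methyl on the neighbouring quaternary C7 (the usual course for a ketone next to an angular methyl), placing the new hydroxyl on the methyl face (6β); this is the opposite of what the target needs and is corrected in step 9.

Step 9
Reactants: 13 2α-isovaleroyloxydauc-4-ene-6β,10β-diol
Product: 15 2α-isovaleroyloxydauc-4-ene-6α,10β-diol, via 6α-chloroacetate 14 (not isolated)
Conditions: PPh3, DIAD, ClCH2CO2H, toluene, 0 °C to rt; then K2CO3, MeOH, 0 °C
Reagents that add atoms: chloroacetic acid, OC(=O)CCl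
Why: Mitsunobu reaction, in which chloroacetate (the acidic nucleophile suited to hindered secondary alcohols) displaces the oxyphosphonium group by SN2 from the open α-face and so inverts C6, followed by mild methanolysis of the chloroacetate, which the hindered isovalerate survives.

Step 10
Reactants: 15 2α-isovaleroyloxydauc-4-ene-6α,10β-diol
Product: 16 4α,5α-epoxy-2α-isovaleroyloxydaucane-6α,10β-diol
Conditions: VO(acac)2 (5 mol %), t-BuOOH (decane), CH2Cl2, 0 °C to rt
Reagents that add atoms: tert-butyl hydroperoxide, CC(C)(C)OO
Why: Hydroxyl-directed vanadium-catalysed epoxidation, in which the alkylperoxide bound to the 6α-oxygen delivers oxygen to the same face of the C4=C5 bond (the reliable cis course for cyclohept-2-enols), setting C4 and C5 with the epoxide oxygen α.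

Step 11
Reactants: 16 4α,5α-epoxy-2α-isovaleroyloxydaucane-6α,10β-diol
Product: 17 2α-isovaleroyloxydauc-4(15)-ene-5α,6α,10β-triol (CNP0204264.1)
Conditions: Cp2TiCl2 (2.5 equiv), Mn dust, THF, rt; dilute aq. HCl work-up
Reagents that add atoms: none
Why: Nugent–RajanBabu opening of the epoxide by trivalent titanium at the more substituted C4–O bond, trapping of the tertiary C4 radical by a second titanium centre and β-hydride elimination towards the unhindered C15 methyl (epoxide-to-allylic-alcohol isomerisation); the C5–O bond is not broken, so C5 keeps the α-configuration from step 10, and the ester and free alcohols are tolerated.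

Compound list
1 | (2E,6E)-farnesol | CC(C)=CCC/C(C)=C/CC/C(C)=C/CO | starting material
2 | (2E,6E)-farnesyl chloride | CC(C)=CCC/C(C)=C/CC/C(C)=C/CCl | intermediate
3 | tris(tetrabutylammonium) hydrogen diphosphate | CCCC[N+](CCCC)(CCCC)CCCC.CCCC[N+](CCCC)(CCCC)CCCC.CCCC[N+](CCCC)(CCCC)CCCC.OP(=O)([O-])OP(=O)([O-])[O-] | starting material
4 | (2E,6E)-farnesyl diphosphate, handled as its ammonium salt, drawn as the free acid | CC(C)=CCC/C(C)=C/CC/C(C)=C/COP(=O)(O)OP(=O)(O)O | intermediate
5 | dauc-4-en-10β-ol: trans-fused bicycle (1α-H, 7β-CH3), C4=C5 alkene with C15 on C4, 10β-OH, 10α-isopropyl | C1=C(C)CC[C@@H]2[C@](C)(CC[C@@]2(O)C(C)C)C1 | intermediate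
6 | 10β-hydroxydauc-4-en-6-one (5 with a C6 ketone) | C1=C(C)CC[C@@H]2[C@](C)(CC[C@@]2(O)C(C)C)C1=O | intermediate
7 | 10β-hydroxydauca-2,4-dien-6-one (6 with an added C2=C3 alkene) | C1=C(C)C=C[C@@H]2[C@](C)(CC[C@@]2(O)C(C)C)C1=O | intermediate
8 | 2α-(pinacolatoboryl)-10β-hydroxydauc-3-en-6-one (allylboronate) | C1C(C)=C[C@H](B3OC(C)(C)C(C)(C)O3)[C@@H]2[C@](C)(CC[C@@]2(O)C(C)C)C1=O | intermediate (not isolated)
9 | 2α,10β-dihydroxydauc-3-en-6-one | C1C(C)=C[C@H](O)[C@@H]2[C@](C)(CC[C@@]2(O)C(C)C)C1=O | intermediate (not isolated)
10 | 2α,10β-dihydroxydauc-4-en-6-one | C1=C(C)C[C@H](O)[C@@H]2[C@](C)(CC[C@@]2(O)C(C)C)C1=O | intermediate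
11 | isovaleric anhydride | CC(C)CC(=O)OC(=O)CC(C)C | starting material
12 | 2α-isovaleroyloxy-10β-hydroxydauc-4-en-6-one | C1=C(C)C[C@H](OC(=O)CC(C)C)[C@@H]2[C@](C)(CC[C@@]2(O)C(C)C)C1=O | intermediate
13 | 2α-isovaleroyloxydauc-4-ene-6β,10β-diol (6-OH on the C14 face) | C1=C(C)C[C@H](OC(=O)CC(C)C)[C@@H]2[C@](C)(CC[C@@]2(O)C(C)C)[C@H]1O | intermediate
14 | 6α-chloroacetoxy-2α-isovaleroyloxydauc-4-en-10β-ol | C1=C(C)C[C@H](OC(=O)CC(C)C)[C@@H]2[C@](C)(CC[C@@]2(O)C(C)C)[C@@H]1OC(=O)CCl | intermediate (not isolated)
15 | 2α-isovaleroyloxydauc-4-ene-6α,10β-diol (6-OH anti to C14) | C1=C(C)C[C@H](OC(=O)CC(C)C)[C@@H]2[C@](C)(CC[C@@]2(O)C(C)C)[C@@H]1O | intermediate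
16 | 4α,5α-epoxy-2α-isovaleroyloxydaucane-6α,10β-diol (epoxide cis to 6-OH, C15 β) | C[C@@]12C[C@H](OC(=O)CC(C)C)[C@@H]3[C@](C)(CC[C@@]3(O)C(C)C)[C@H](O)[C@@H]1O2 | intermediate
17 | 2α-isovaleroyloxydauc-4(15)-ene-5α,6α,10β-triol (CNP0204264.1) | C=C1C[C@H](OC(=O)CC(C)C)[C@@H]2[C@](C)(CC[C@@]2(O)C(C)C)[C@H](O)[C@@H]1O | target

Total steps: 11. Longest linear sequence: 11 steps (1 to 17).

Steps most likely to fail

Step 3 (carries the new-method label). The cyclase may let the cation run on to other products (a second hydride shift to the carotol-type fusion alcohol, proton loss to daucene-type olefins, Markovnikov closure to bisabolyl products), or turn over too slowly for material supply. The fallback uses known chemistry and relays through the natural series. It sets out from isovaleric anhydride 11 and does not need 1–10. Commercial ferutinin F1, the 2α-(4-hydroxybenzoate) of the 2α,10β-diol, is saponified (KOH, MeOH, reflux) to jaeschkeanadiol F2. Its secondary 2α-hydroxyl is acylated with 11 (DMAP, pyridine) to the 2α-isovalerate F3. Dirhodium-catalysed allylic oxidation with t-BuOOH, as in step 4, then gives enone 12, where the route is rejoined.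

Step 6. The boryl copper may add from the β-face (delivery by the C10 alkoxide) or at C4, and the alkene may not return fully into conjugation in the seven-membered ring. The fallback sets C2 by a hydroxyl-directed reduction instead of by the addition. It sets out from dienone 7: the borylation and oxidation are run without regard to the C2 configuration, giving the epimeric alcohol, 2β-hydroxy enone F4. Dess–Martin oxidation gives the 2,6-dione F5. Me4NBH(OAc)3 in MeCN/AcOH (Evans–Saksena reduction) then delivers hydride from the boron bound to the C10 hydroxyl to the β-face of the C2 ketone; the C6 enone carbonyl has no β-hydroxyl and is left. This gives 2α-alcohol 10, where the route is rejoined.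

Step 9. Elimination to a diene or SN2′ attack at C4 may outrun substitution at the hindered C6 next to the quaternary C7. The fallback replaces inversion by a catalyst-controlled reduction. It sets out from enone 12: Corey–Bakshi–Shibata reduction with the enantiomer of the methyl oxazaborolidine that delivers hydride to the β-face (quaternary C7 as the large group, the C5=C4 alkene as the small one; the enantiomer is to be fixed on a model ketone) gives the 6α-alcohol 15 directly, where the route is rejoined. No compound outside the list is made (F0).

Further compounds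
F1 | step 3 | ferutinin: 2α-(4-hydroxybenzoyloxy)dauc-4-en-10β-ol | C1=C(C)C[C@H](OC(=O)c3ccc(O)cc3)[C@@H]2[C@](C)(CC[C@@]2(O)C(C)C)C1
F2 | step 3 | jaeschkeanadiol: dauc-4-ene-2α,10β-diol | C1=C(C)C[C@H](O)[C@@H]2[C@](C)(CC[C@@]2(O)C(C)C)C1
F3 | step 3 | 2α-isovaleroyloxydauc-4-en-10β-ol | C1=C(C)C[C@H](OC(=O)CC(C)C)[C@@H]2[C@](C)(CC[C@@]2(O)C(C)C)C1
F4 | step 6 | 2β,10β-dihydroxydauc-4-en-6-one | C1=C(C)C[C@@H](O)[C@@H]2[C@](C)(CC[C@@]2(O)C(C)C)C1=O
F5 | step 6 | 10β-hydroxydauc-4-ene-2,6-dione | C1=C(C)CC(=O)[C@@H]2[C@](C)(CC[C@@]2(O)C(C)C)C1=O
F0 | step 9 | none | none
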